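I began with the easy step, the balance of the free catalyst, the reagent charged in the smaller amount as starting material turns into product. At 34 h blue, with twice the starting material of ochre, stood at 0.743 M against 0.625 M, while teal, with more catalyst, stood at 1.000 M, so I supposed that each turnover costs free catalyst a fixed small share.

| flask | starting material | free catalyst | time |
|---|---|---|---|
| ochre | 1.00 M | 0.00200 M |  |
| teal | 1.00 M | 0.00600 M |  |
| blue | 2.00 M | 0.00200 M |  |
| grey | 1.00 M | 0.00200 M | 120 h |

- ochre run (time / h: [product] / M): 2.3: 0.162; 4.0: 0.244; 6.8: 0.342; 12: 0.453; 20: 0.540; 34: 0.625; 58: 0.680
- teal run (time / h: [product] / M): 2.3: 0.417; 4.0: 0.577; 6.8: 0.743; 12: 0.889; 20: 0.966; 34: 1.000; 58: 1.002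
- blue run (time / h: [product] / M): 2.3: 0.288; 4.0: 0.412; 6.8: 0.532; 12: 0.629; 20: 0.689; 34: 0.743; 58: 0.813

(scatter of a reading: 0.005 M)

- order of the initial rate in [free catalyst], near the charge of the ochre run, the rate being that where two percent of its starting material are product
- order of the initial rate in [starting material], near the charge of the ochre run, the rate being that where two percent of its starting material are product (one fixed amount of product, the same in the runs compared)
- product in the grey run at 120 h, as a share of the starting material charged

- Overall: starting material -> product, with free catalyst as catalyst.
- Constant volume, constant temperature.
- An order is taken over about fifteen percent of the charge, up and down.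

Blue's last two readings rise by 0.00292 M h⁻¹, which I read as a slow leak, and running that line back to time zero left 0.644 M of catalysed product. Dividing by blue's catalyst gave n = 322, the product one catalyst makes in its working life, its turnover number. With c the free catalyst charged and s the starting material charged, Φ = nc/s is the share of the charge that the catalyst can turn over.

| Flask | Φ | Share at last reading |
|---|---|---|
| ochre | 0.644 | 0.680 |
| teal | 1.93 | 1.00 |
| blue | 0.322 | 0.406 |

Teal, with Φ above one, reached full conversion, but ochre and blue stood above their Φ, so one number was not enough. Blue's rise over its remaining starting material gave a leak constant k = 0.00239 h⁻¹, and I let the part Φ leaves unturned shrink as exp(−kt). That gave ochre 69.0% at 58 h, against 68.0% read, and grey, with Φ = 0.644, 73.3% at 120 h.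

The forecast, which said that something “titrates catalyst tightly”, gave orders of 1.03 in free catalyst and 1 in starting material, and 74% for grey, above my figure. I made no separate reckoning of the orders.

The flask gave orders of 1.0 and 1.0, and 73.6% for grey, under these steps:

    free catalyst + starting material → product + free catalyst (43.20 M⁻¹ h⁻¹)
    starting material → product (0.002264 h⁻¹)
    free catalyst + starting material → spent catalyst + starting material (0.1357 M⁻¹ h⁻¹)

The passing of free catalyst into spent catalyst moves the readings by 94 times the scatter, root mean square. Grey's Φ stands 9.2 percentage points below its share at 120 h. In blue, Φ and the leak put product at half the charge at 128 h, and blue reached it at 135 h.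

Readings and results were computed for substances that don't exist; the scatter is artificial.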